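**Retrosynthetic overview**
1. The seven-membered ring is closed last, at C4–C5, by a Ni/Cr alkenyl iodide–aldehyde (Nozaki–Hiyama–Kishi) cyclisation; the five-membered ring is carried from the first step.
2. The C8–C8a bond and the C1 exocyclic methylene come from one chromium-mediated allylation that joins allylic bromide 15 (fragment A, C8: cyclopentene plus C4 alkenyl iodide) to aldehyde 35 (fragment B, C12: C5–C8 plus the diacetoxy side chain).
3. Fragment A comes from (S)-4-hydroxycyclopent-2-enone: anti 1,4-addition then elimination (C3a), Baylis–Hillman hydroxymethylation, Luche reduction (C2).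
4. Fragment B comes from propanal and a nitroalkene by enamine Michael addition (C7, C1′), then γ-silyloxyallylstannane addition (C2′, C3′), cross-metathesis with 2-methylbut-2-ene, and nitro-to-aldehyde conversion.

Conventions and assumption: the core is numbered as decahydroazulene (C1 =CH2, C2 OH, C3, C3a, C4 =CH2, C5 OH, C6, C7 side chain, C8 OH, C8a) and the side chain C1′–C5′ outward from the ring; TBS = tert-butyldimethylsilyl, PMB = 4-methoxybenzyl; all numbered starting materials are assumed to be commercial.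

**Route**

Step 1
Reactants: 1 (S)-4-hydroxycyclopent-2-en-1-one
Product: 2 (S)-4-(TBSO)cyclopent-2-en-1-one
Conditions: TBSCl, imidazole, CH2Cl2, 0 °C → rt
Reagents that add atoms: tert-butyldimethylsilyl chloride, CC(C)(C)[Si](C)(C)Cl
Why: Imidazole-assisted silylation of the secondary alcohol; the stereocentre is not touched.

Step 2
Reactants: 2 (S)-4-(TBSO)cyclopent-2-en-1-one; 3 (1-bromoethenyl)trimethylsilane
Product: 6 (3S,4S)-4-(TBSO)-3-[1-(trimethylsilyl)ethenyl]cyclopentan-1-one, via [1-(trimethylsilyl)ethenyl]magnesium bromide 4 (not isolated), via trimethylsilyl enol ether 5 (not isolated)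
Conditions: 3, Mg, THF, 40 °C; then CuBr·SMe2 (10 mol %), Me3SiCl, 2, THF, −78 °C; 1 M HCl work-up
Reagents that add atoms: none
Why: Copper-catalysed Grignard 1,4-addition in which the alkenyl group enters anti to the adjacent silyloxy group (1,2-induction), setting the future C3a centre trans to the oxygen.

Step 3
Reactants: 6 (3S,4S)-4-(TBSO)-3-[1-(trimethylsilyl)ethenyl]cyclopentan-1-one
Product: 8 (S)-4-[1-(trimethylsilyl)ethenyl]cyclopent-2-en-1-one, via β-hydroxy ketone 7 (not isolated)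
Conditions: AcOH/THF/H2O (3:1:1), 65 °C
Reagents that add atoms: none
Why: Acidic desilylation and β-elimination of the β-hydroxy ketone give the 4-substituted enone; acid is used because base would move the double bond through the doubly allylic C4–H.

Step 4
Reactants: 8 (S)-4-[1-(trimethylsilyl)ethenyl]cyclopent-2-en-1-one
Product: 9 (S)-4-(1-iodoethenyl)cyclopent-2-en-1-one
Conditions: N-iodosuccinimide, (CF3)2CHOH, 0 °C, dark
Reagents that add atoms: N-iodosuccinimide, O=C1CCC(=O)N1I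
Why: ipso-Iododesilylation of the 1,1-disubstituted vinylsilane; the electron-poor enone alkene does not react.

Step 5
Reactants: 9 (S)-4-(1-iodoethenyl)cyclopent-2-en-1-one; 10 formaldehyde
Product: 11 (S)-2-(hydroxymethyl)-4-(1-iodoethenyl)cyclopent-2-en-1-one
Conditions: 37% aq. CH2O, imidazole (1 equiv), THF/H2O (1:1), rt
Reagents that add atoms: none
Why: Morita–Baylis–Hillman hydroxymethylation at the enone α-carbon under a weakly basic nucleophilic catalyst that should leave C4 untouched.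

Step 6
Reactants: 11 (S)-2-(hydroxymethyl)-4-(1-iodoethenyl)cyclopent-2-en-1-one
Product: 12 (1R,4S)-2-(hydroxymethyl)-4-(1-iodoethenyl)cyclopent-2-en-1-ol
Conditions: NaBH4, CeCl3·7H2O, MeOH, −78 °C
Reagents that add atoms: none
Why: Luche 1,2-reduction in which hydride attacks the carbonyl anti to the C4 alkenyl group, giving the cis-1,4 alcohol and so setting the future C2 centre.

Step 7
Reactants: 12 (1R,4S)-2-(hydroxymethyl)-4-(1-iodoethenyl)cyclopent-2-en-1-ol
Product: 13 (1R,4S)-1-(TBSO)-2-[(TBSO)methyl]-4-(1-iodoethenyl)cyclopent-2-ene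
Conditions: TBSCl (2.5 equiv), imidazole, DMF, rt
Reagents that add atoms: tert-butyldimethylsilyl chloride, CC(C)(C)[Si](C)(C)Cl
Why: Exhaustive silylation of both alcohols, so that the less hindered primary ether can be removed selectively in the next step.

Step 8
Reactants: 13 (1R,4S)-1-(TBSO)-2-[(TBSO)methyl]-4-(1-iodoethenyl)cyclopent-2-ene
Product: 14 [(3S,5R)-5-(TBSO)-3-(1-iodoethenyl)cyclopent-1-en-1-yl]methanol
Conditions: HF·pyridine, pyridine, THF, 0 °C
Reagents that add atoms: none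
Why: Buffered fluoride cleaves the primary silyl ether much faster than the hindered secondary one.

Step 9
Reactants: 14 [(3S,5R)-5-(TBSO)-3-(1-iodoethenyl)cyclopent-1-en-1-yl]methanol
Product: 15 (1R,4S)-2-(bromomethyl)-1-(TBSO)-4-(1-iodoethenyl)cyclopent-2-ene
Conditions: CBr4, PPh3, 2,6-lutidine, CH2Cl2, −20 → 0 °C
Reagents that add atoms: carbon tetrabromide, BrC(Br)(Br)Br
Why: Appel bromination of the primary allylic alcohol by SN2 displacement; no stereocentre is involved.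

Step 10
Reactants: 16 propane-1,3-diol
Product: 17 3-(PMBO)propan-1-ol
Conditions: NaH (1 equiv), 4-MeOC6H4CH2Cl, n-Bu4NI (cat.), THF/DMF, 0 °C → rt (diol 3 equiv)
Reagents that add atoms: 4-methoxybenzyl chloride, COc1ccc(CCl)cc1
Why: Williamson mono-etherification, made selective by the excess of diol.

Step 11
Reactants: 17 3-(PMBO)propan-1-ol
Product: 18 3-(PMBO)propanal
Conditions: TEMPO (10 mol %), PhI(OAc)2, CH2Cl2, rt
Reagents that add atoms: none
Why: Oxoammonium-mediated oxidation of the primary alcohol stops at the aldehyde.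

Step 12
Reactants: 18 3-(PMBO)propanal; 19 nitromethane
Product: 20 4-(PMBO)-1-nitrobutan-2-ol (racemic)
Conditions: MeNO2 (5 equiv), Et3N (20 mol %), THF, 0 °C → rt
Reagents that add atoms: none
Why: Henry (nitroaldol) addition; the new carbinol centre is removed in the next step.

Step 13
Reactants: 20 4-(PMBO)-1-nitrobutan-2-ol
Product: 22 (E)-4-(PMBO)-1-nitrobut-1-ene, via mesylate 21 (not isolated)
Conditions: MsCl, Et3N (2.5 equiv), CH2Cl2, −20 → 0 °C
Reagents that add atoms: none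
Why: Mesylation and E1cB elimination give the thermodynamically favoured (E)-nitroalkene.

Step 14
Reactants: 22 (E)-4-(PMBO)-1-nitrobut-1-ene; 23 propanal
Product: 24 (2R,3R)-2-methyl-3-(nitromethyl)-5-(PMBO)pentanal
Conditions: (S)-2-[diphenyl(trimethylsilyloxy)methyl]pyrrolidine (10 mol %), 4-nitrophenol (10 mol %), propanal (3 equiv), toluene, 0 °C
Reagents that add atoms: none
Why: Enamine-catalysed Michael addition in which the (S)-catalyst shields one enamine face and the acyclic synclinal transition state gives the syn adduct, setting C7 and C1′.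

Step 15
Reactants: 25 prop-2-en-1-ol
Product: 26 tert-butyldimethyl(prop-2-en-1-yloxy)silane
Conditions: TBSCl, imidazole, CH2Cl2, rt
Reagents that add atoms: tert-butyldimethylsilyl chloride, CC(C)(C)[Si](C)(C)Cl
Why: Routine silylation of the primary alcohol.

Step 16
Reactants: 26 tert-butyldimethyl(prop-2-en-1-yloxy)silane
Product: 28 (Z)-1-(TBSO)-3-(tributylstannyl)prop-1-ene, via allyllithium reagent 27 (not isolated)
Conditions: s-BuLi, THF/HMPA, −78 °C; then n-Bu3SnCl
Reagents that add atoms: tributyltin chloride, CCCC[Sn](Cl)(CCCC)CCCC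
Why: Deprotonation next to oxygen gives the internally coordinated (Z)-oxyallyl anion, which is stannylated at the γ-carbon.

Step 17
Reactants: 24 (2R,3R)-2-methyl-3-(nitromethyl)-5-(PMBO)pentanal; 28 (Z)-1-(TBSO)-3-(tributylstannyl)prop-1-ene
Product: 29 (3S,4S,5R,6R)-3-(TBSO)-5-methyl-6-(nitromethyl)-8-(PMBO)oct-1-en-4-ol
Conditions: BF3·OEt2 (2 equiv), CH2Cl2, −78 °C
Reagents that add atoms: none
Why: Lewis-acid-promoted SE2′ addition of the γ-silyloxyallylstannane through an open transition state gives the syn 1,2-diol relationship (C2′/C3′) with Felkin–Anh attack on the α-methyl aldehyde (C1′/C2′ syn).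

Step 18
Reactants: 29 (3S,4S,5R,6R)-3-(TBSO)-5-methyl-6-(nitromethyl)-8-(PMBO)oct-1-en-4-ol
Product: 30 (3S,4S,5R,6R)-5-methyl-6-(nitromethyl)-8-(PMBO)oct-1-ene-3,4-diol
Conditions: HF·pyridine, pyridine, THF, 0 °C → rt
Reagents that add atoms: none
Why: Fluoride cleaves the allylic silyl ether; the benzylic ether and the nitro group are unaffected.

Step 19
Reactants: 30 (3S,4S,5R,6R)-5-methyl-6-(nitromethyl)-8-(PMBO)oct-1-ene-3,4-diol; 31 2-methylbut-2-ene
Product: 32 (4S,5S,6R,7R)-2,6-dimethyl-7-(nitromethyl)-9-(PMBO)non-2-ene-4,5-diol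
Conditions: second-generation Grubbs catalyst (H2IMes)(PCy3)Cl2Ru=CHPh (5 mol %), 2-methylbut-2-ene/CH2Cl2 (1:1), 40 °C, sealed tube
Reagents that add atoms: none
Why: Olefin cross-metathesis with an excess of the trisubstituted partner converts the vinyl group into the 2-methylprop-1-enyl group and releases propene.

Step 20
Reactants: 32 (4S,5S,6R,7R)-2,6-dimethyl-7-(nitromethyl)-9-(PMBO)non-2-ene-4,5-diol
Product: 33 (4S,5S,6R,7R)-2,6-dimethyl-7-(nitromethyl)-9-(PMBO)non-2-ene-4,5-diyl diacetate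
Conditions: Ac2O, pyridine, rt
Reagents that add atoms: acetic anhydride, CC(=O)OC(C)=O
Why: Acetylation of both secondary alcohols; no acylation catalyst is added, to avoid O-acylation of the nitronate and nitrile oxide formation.

Step 21
Reactants: 33 (4S,5S,6R,7R)-2,6-dimethyl-7-(nitromethyl)-9-(PMBO)non-2-ene-4,5-diyl diacetate
Product: 34 (4S,5S,6R,7R)-7-[(hydroxyimino)methyl]-2,6-dimethyl-9-(PMBO)non-2-ene-4,5-diyl diacetate (E/Z mixture)
Conditions: SnCl2·2H2O, PhSH, Et3N, MeCN, rt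
Reagents that add atoms: none
Why: A divalent tin thiolate complex reduces the primary nitro group to the oxime under near-neutral conditions that spare the acetates and the C7 centre.

Step 22
Reactants: 34 (4S,5S,6R,7R)-7-[(hydroxyimino)methyl]-2,6-dimethyl-9-(PMBO)non-2-ene-4,5-diyl diacetate
Product: 35 (4S,5S,6R,7R)-7-formyl-2,6-dimethyl-9-(PMBO)non-2-ene-4,5-diyl diacetate
Conditions: TiCl3 (aq.), NH4OAc, 1,4-dioxane/H2O, pH 6, rt
Reagents that add atoms: water, O
Why: Trivalent titanium cleaves the N–O bond and the resulting imine hydrolyses at buffered pH (reductive Nef-type deoximation), so the α-stereocentre is not epimerised.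

Step 23
Reactants: 15 (1R,4S)-2-(bromomethyl)-1-(TBSO)-4-(1-iodoethenyl)cyclopent-2-ene; 35 (4S,5S,6R,7R)-7-formyl-2,6-dimethyl-9-(PMBO)non-2-ene-4,5-diyl diacetate
Product: 37 (4S,5S,6R,7R)-7-[(S)-hydroxy{(1R,3R,5S)-3-(TBSO)-5-(1-iodoethenyl)-2-methylidenecyclopentyl}methyl]-2,6-dimethyl-9-(PMBO)non-2-ene-4,5-diyl diacetate, via allylchromium dichloride 36 (not isolated)
Conditions: CrCl2 (4 equiv), THF, 0 °C → rt
Reagents that add atoms: none
Why: Nozaki–Hiyama allylation, in which divalent chromium converts the allylic bromide into allylchromium 36 (the alkenyl iodide is inert without nickel). The reagent adds through its ring carbon in a chair transition state, on the face anti to the C3a and C2 substituents, giving the anti C8a/C8 and Felkin–Anh C8/C7 relationships and unveiling the C1 exocyclic methylene.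

Step 24
Reactants: 37 (the homoallylic alcohol of step 23)
Product: 38 (4S,5S,6R,7R)-7-[(S)-(TBSO){(1R,3R,5S)-3-(TBSO)-5-(1-iodoethenyl)-2-methylidenecyclopentyl}methyl]-2,6-dimethyl-9-(PMBO)non-2-ene-4,5-diyl diacetate
Conditions: TBSOTf, 2,6-lutidine, CH2Cl2, −78 → 0 °C
Reagents that add atoms: tert-butyldimethylsilyl trifluoromethanesulfonate, CC(C)(C)[Si](C)(C)OS(=O)(=O)C(F)(F)F
Why: The silyl triflate protects the hindered C8 alcohol, which would otherwise form a lactol with the C5 aldehyde made in step 26.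

Step 25
Reactants: 38 (the bis-silyl ether of step 24)
Product: 39 (4S,5S,6R,7R)-9-hydroxy-7-[(S)-(TBSO){(1R,3R,5S)-3-(TBSO)-5-(1-iodoethenyl)-2-methylidenecyclopentyl}methyl]-2,6-dimethylnon-2-ene-4,5-diyl diacetate
Conditions: DDQ, CH2Cl2/pH 7 buffer (10:1), 0 °C
Reagents that add atoms: none
Why: Oxidative cleavage of the electron-rich benzylic ether leaves silyl ethers, acetates, alkenes and the alkenyl iodide intact.

Step 26
Reactants: 39 (the primary alcohol of step 25)
Product: 40 (4S,5S,6R,7R)-7-[(S)-(TBSO){(1R,3R,5S)-3-(TBSO)-5-(1-iodoethenyl)-2-methylidenecyclopentyl}methyl]-2,6-dimethyl-9-oxonon-2-ene-4,5-diyl diacetate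
Conditions: Dess–Martin periodinane, NaHCO3, CH2Cl2, 0 °C → rt
Reagents that add atoms: none
Why: Mild buffered hypervalent-iodine oxidation of the primary alcohol to the aldehyde.

Step 27
Reactants: 40 (the iodo aldehyde of step 26)
Product: 42 (2R,3S,4S)-2-[(2R,3aS,5S,7R,8S,8aR)-2,8-bis(TBSO)-5-hydroxy-1,4-dimethylidenedecahydroazulen-7-yl]-6-methylhept-5-ene-3,4-diyl diacetate, via alkenylchromium dichloride 41 (not isolated)
Conditions: CrCl2 (10 equiv), NiCl2 (2 mol %), DMSO, rt, 0.003 M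
Reagents that add atoms: none
Why: Nozaki–Hiyama–Kishi reaction, in which nickel-catalysed formation of alkenylchromium 41 is followed by intramolecular addition to the aldehyde, closing the trans-fused seven-membered ring. The 5S carbinol is the expected (not assured) major epimer, from attack anti to the C3a–C3 bond with the chromium alkoxide pseudo-equatorial.

Step 28
Reactants: 42 (the bis-silyl ether of step 27)
Product: 43 (2R,3S,4S)-2-[(2R,3aS,5S,7R,8S,8aR)-2,5,8-trihydroxy-1,4-dimethylidenedecahydroazulen-7-yl]-6-methylhept-5-ene-3,4-diyl diacetate (CNP0172457.3)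
Conditions: HF·pyridine, pyridine, THF, 0 °C → rt
Reagents that add atoms: none
Why: Buffered fluoride removes both silyl ethers without hydrolysing or migrating the two acetates.

**Compound list**

1 | (S)-4-hydroxycyclopent-2-en-1-one | O=C1C=C[C@@H](O)C1 | starting material
2 | (S)-4-(TBSO)cyclopent-2-en-1-one | O=C1C=C[C@@H](O[Si](C)(C)C(C)(C)C)C1 | intermediate
3 | (1-bromoethenyl)trimethylsilane | C=C(Br)[Si](C)(C)C | starting material
4 | [1-(trimethylsilyl)ethenyl]magnesium bromide | C=C([Mg]Br)[Si](C)(C)C | intermediate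
5 | trimethylsilyl enol ether of 6: (1S,2S)-1-(TBSO)-2-[1-(trimethylsilyl)ethenyl]-4-[(trimethylsilyl)oxy]cyclopent-3-ene | C[Si](C)(C)OC1=C[C@H](C(=C)[Si](C)(C)C)[C@@H](O[Si](C)(C)C(C)(C)C)C1 | intermediate
6 | (3S,4S)-4-(TBSO)-3-[1-(trimethylsilyl)ethenyl]cyclopentan-1-one | O=C1C[C@H](C(=C)[Si](C)(C)C)[C@@H](O[Si](C)(C)C(C)(C)C)C1 | intermediate
7 | (3S,4S)-4-hydroxy-3-[1-(trimethylsilyl)ethenyl]cyclopentan-1-one | O=C1C[C@H](C(=C)[Si](C)(C)C)[C@@H](O)C1 | intermediate
8 | (S)-4-[1-(trimethylsilyl)ethenyl]cyclopent-2-en-1-one | O=C1C=C[C@@H](C(=C)[Si](C)(C)C)C1 | intermediate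
9 | (S)-4-(1-iodoethenyl)cyclopent-2-en-1-one | O=C1C=C[C@@H](C(I)=C)C1 | intermediate
10 | formaldehyde | C=O | starting material
11 | (S)-2-(hydroxymethyl)-4-(1-iodoethenyl)cyclopent-2-en-1-one | O=C1C(CO)=C[C@@H](C(I)=C)C1 | intermediate
12 | (1R,4S)-2-(hydroxymethyl)-4-(1-iodoethenyl)cyclopent-2-en-1-ol | OCC1=C[C@@H](C(I)=C)C[C@H]1O | intermediate
13 | (1R,4S)-1-(TBSO)-2-[(TBSO)methyl]-4-(1-iodoethenyl)cyclopent-2-ene | CC(C)(C)[Si](C)(C)OCC1=C[C@@H](C(I)=C)C[C@H]1O[Si](C)(C)C(C)(C)C | intermediate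
14 | [(3S,5R)-5-(TBSO)-3-(1-iodoethenyl)cyclopent-1-en-1-yl]methanol | OCC1=C[C@@H](C(I)=C)C[C@H]1O[Si](C)(C)C(C)(C)C | intermediate
15 | (1R,4S)-2-(bromomethyl)-1-(TBSO)-4-(1-iodoethenyl)cyclopent-2-ene | BrCC1=C[C@@H](C(I)=C)C[C@H]1O[Si](C)(C)C(C)(C)C | intermediate
16 | propane-1,3-diol | OCCCO | starting material
17 | 3-(PMBO)propan-1-ol | OCCCOCc1ccc(OC)cc1 | intermediate
18 | 3-(PMBO)propanal | O=CCCOCc1ccc(OC)cc1 | intermediate
19 | nitromethane | C[N+](=O)[O-] | starting material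
20 | 4-(PMBO)-1-nitrobutan-2-ol (racemic) | OC(C[N+](=O)[O-])CCOCc1ccc(OC)cc1 | intermediate
21 | 4-(PMBO)-1-nitrobutan-2-yl methanesulfonate | CS(=O)(=O)OC(C[N+](=O)[O-])CCOCc1ccc(OC)cc1 | intermediate
22 | (E)-4-(PMBO)-1-nitrobut-1-ene | [O-][N+](=O)/C=C/CCOCc1ccc(OC)cc1 | intermediate
23 | propanal | CCC=O | starting material
24 | (2R,3R)-2-methyl-3-(nitromethyl)-5-(PMBO)pentanal | [O-][N+](=O)C[C@@H]([C@@H](C)C=O)CCOCc1ccc(OC)cc1 | intermediate
25 | prop-2-en-1-ol | C=CCO | starting material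
26 | tert-butyldimethyl(prop-2-en-1-yloxy)silane | C=CCO[Si](C)(C)C(C)(C)C | intermediate
27 | [(Z)-3-(TBSO)prop-2-en-1-yl]lithium | [Li]C/C=C\O[Si](C)(C)C(C)(C)C | intermediate
28 | (Z)-1-(TBSO)-3-(tributylstannyl)prop-1-ene | CCCC[Sn](CCCC)(CCCC)C/C=C\O[Si](C)(C)C(C)(C)C | intermediate
29 | (3S,4S,5R,6R)-3-(TBSO)-5-methyl-6-(nitromethyl)-8-(PMBO)oct-1-en-4-ol | [O-][N+](=O)C[C@@H]([C@@H](C)[C@H](O)[C@H](C=C)O[Si](C)(C)C(C)(C)C)CCOCc1ccc(OC)cc1 | intermediate
30 | (3S,4S,5R,6R)-5-methyl-6-(nitromethyl)-8-(PMBO)oct-1-ene-3,4-diol | [O-][N+](=O)C[C@@H]([C@@H](C)[C@H](O)[C@H](C=C)O)CCOCc1ccc(OC)cc1 | intermediate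
31 | 2-methylbut-2-ene | CC=C(C)C | starting material
32 | (4S,5S,6R,7R)-2,6-dimethyl-7-(nitromethyl)-9-(PMBO)non-2-ene-4,5-diol | [O-][N+](=O)C[C@@H]([C@@H](C)[C@H](O)[C@H](C=C(C)C)O)CCOCc1ccc(OC)cc1 | intermediate
33 | (4S,5S,6R,7R)-2,6-dimethyl-7-(nitromethyl)-9-(PMBO)non-2-ene-4,5-diyl diacetate | [O-][N+](=O)C[C@@H]([C@@H](C)[C@H](OC(C)=O)[C@H](C=C(C)C)OC(C)=O)CCOCc1ccc(OC)cc1 | intermediate
34 | (4S,5S,6R,7R)-7-[(hydroxyimino)methyl]-2,6-dimethyl-9-(PMBO)non-2-ene-4,5-diyl diacetate | ON=C[C@@H]([C@@H](C)[C@H](OC(C)=O)[C@H](C=C(C)C)OC(C)=O)CCOCc1ccc(OC)cc1 | intermediate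
35 | (4S,5S,6R,7R)-7-formyl-2,6-dimethyl-9-(PMBO)non-2-ene-4,5-diyl diacetate | O=C[C@@H]([C@@H](C)[C@H](OC(C)=O)[C@H](C=C(C)C)OC(C)=O)CCOCc1ccc(OC)cc1 | intermediate
36 | {[(3S,5R)-5-(TBSO)-3-(1-iodoethenyl)cyclopent-1-en-1-yl]methyl}chromium dichloride | Cl[Cr](Cl)CC1=C[C@@H](C(I)=C)C[C@H]1O[Si](C)(C)C(C)(C)C | intermediate
37 | (4S,5S,6R,7R)-7-[(S)-hydroxy{(1R,3R,5S)-3-(TBSO)-5-(1-iodoethenyl)-2-methylidenecyclopentyl}methyl]-2,6-dimethyl-9-(PMBO)non-2-ene-4,5-diyl diacetate | C=C1[C@H]([C@@H](O)[C@@H]([C@@H](C)[C@H](OC(C)=O)[C@H](C=C(C)C)OC(C)=O)CCOCc2ccc(OC)cc2)[C@@H](C(I)=C)C[C@H]1O[Si](C)(C)C(C)(C)C | intermediate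
38 | C8-O-TBS ether of 37 | C=C1[C@H]([C@@H](O[Si](C)(C)C(C)(C)C)[C@@H]([C@@H](C)[C@H](OC(C)=O)[C@H](C=C(C)C)OC(C)=O)CCOCc2ccc(OC)cc2)[C@@H](C(I)=C)C[C@H]1O[Si](C)(C)C(C)(C)C | intermediate
39 | primary alcohol (PMB removed from 38) | C=C1[C@H]([C@@H](O[Si](C)(C)C(C)(C)C)[C@@H]([C@@H](C)[C@H](OC(C)=O)[C@H](C=C(C)C)OC(C)=O)CCO)[C@@H](C(I)=C)C[C@H]1O[Si](C)(C)C(C)(C)C | intermediate
40 | aldehyde (9-oxo compound from 39) | C=C1[C@H]([C@@H](O[Si](C)(C)C(C)(C)C)[C@@H]([C@@H](C)[C@H](OC(C)=O)[C@H](C=C(C)C)OC(C)=O)CC=O)[C@@H](C(I)=C)C[C@H]1O[Si](C)(C)C(C)(C)C | intermediate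
41 | alkenylchromium dichloride from 40 (CrCl2 in place of iodine) | C=C1[C@H]([C@@H](O[Si](C)(C)C(C)(C)C)[C@@H]([C@@H](C)[C@H](OC(C)=O)[C@H](C=C(C)C)OC(C)=O)CC=O)[C@@H](C(=C)[Cr](Cl)Cl)C[C@H]1O[Si](C)(C)C(C)(C)C | intermediate
42 | (2R,3S,4S)-2-[(2R,3aS,5S,7R,8S,8aR)-2,8-bis(TBSO)-5-hydroxy-1,4-dimethylidenedecahydroazulen-7-yl]-6-methylhept-5-ene-3,4-diyl diacetate | C=C1[C@@H]2[C@@H](O[Si](C)(C)C(C)(C)C)[C@@H]([C@@H](C)[C@H](OC(C)=O)[C@H](C=C(C)C)OC(C)=O)C[C@H](O)C(=C)[C@H]2C[C@H]1O[Si](C)(C)C(C)(C)C | intermediate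
43 | (2R,3S,4S)-2-[(2R,3aS,5S,7R,8S,8aR)-2,5,8-trihydroxy-1,4-dimethylidenedecahydroazulen-7-yl]-6-methylhept-5-ene-3,4-diyl diacetate | C=C1[C@@H]2[C@@H](O)[C@@H]([C@@H](C)[C@H](OC(C)=O)[C@H](C=C(C)C)OC(C)=O)C[C@H](O)C(=C)[C@H]2C[C@H]1O | target

**Step count and risks**

Total steps: 28. Longest linear sequence: 17 steps (10–14, 17–22, then 23–28, from propane-1,3-diol); the fragment A branch is 9 steps (1–9) and the stannane branch 2 steps (15–16).

Most likely to fail:

Step 5 (Baylis–Hillman reaction on a hindered, base-sensitive 4-alkenyl enone, where slow addition or double-bond migration is possible). The fallback sets out from enone 8 and comes back at 11, replacing the amine-catalysed aldol-type bond formation by a base-free cross-coupling. α-Iodination with I2 and pyridine in CH2Cl2 gives (S)-2-iodo-4-[1-(trimethylsilyl)ethenyl]cyclopent-2-en-1-one F1. Stille coupling with (tributylstannyl)methanol (Pd2(dba)3, AsPh3, CuI, NMP, rt) gives (S)-2-(hydroxymethyl)-4-[1-(trimethylsilyl)ethenyl]cyclopent-2-en-1-one F2. Iododesilylation under the conditions of step 4 then gives 11.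

Step 23 (fragment union: three stereochemical elements must cooperate, and the alkenyl iodide must survive divalent chromium). The fallback sets out from bromide 15 and comes back at 37, replacing the in situ organochromium reagent by an isolated allylboronate. Zinc dust in THF at 0 °C (the alkenyl iodide does not insert) gives bromo{[(3S,5R)-5-(TBSO)-3-(1-iodoethenyl)cyclopent-1-en-1-yl]methyl}zinc F3. Trapping with 2-isopropoxy-4,4,5,5-tetramethyl-1,3,2-dioxaborolane gives the purifiable 2-{[(3S,5R)-5-(TBSO)-3-(1-iodoethenyl)cyclopent-1-en-1-yl]methyl}-4,4,5,5-tetramethyl-1,3,2-dioxaborolane F4. Allylboration of aldehyde 35 with Sc(OTf)3 (10 mol %) in CH2Cl2 at −78 °C goes through the same closed chair transition state (anti, Felkin–Anh) and gives 37 with no chromium present.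

Step 27 (seven-membered ring closure; the configuration at C5 is not securely predictable). The fallback sets out from aldehyde 40 and comes back at 42, setting C5 by reagent-controlled ketone reduction instead of in the cyclisation. If the cyclisation gives mainly the (5R)-epimer of 42 F5, the epimer mixture is oxidised with Dess–Martin periodinane to (2R,3S,4S)-2-[(2R,3aS,7R,8S,8aR)-2,8-bis(TBSO)-1,4-dimethylidene-5-oxodecahydroazulen-7-yl]-6-methylhept-5-ene-3,4-diyl diacetate F6. This exocyclic enone is reduced with (R)-2-methyl-CBS-oxazaborolidine and catecholborane in toluene at −78 °C (the alkenyl side acts as the large group), giving the 5S alcohol 42.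

**Further compounds**

F1 | step 5 | (S)-2-iodo-4-[1-(trimethylsilyl)ethenyl]cyclopent-2-en-1-one | O=C1C(I)=C[C@@H](C(=C)[Si](C)(C)C)C1
F2 | step 5 | (S)-2-(hydroxymethyl)-4-[1-(trimethylsilyl)ethenyl]cyclopent-2-en-1-one | O=C1C(CO)=C[C@@H](C(=C)[Si](C)(C)C)C1
F3 | step 23 | bromo{[(3S,5R)-5-(TBSO)-3-(1-iodoethenyl)cyclopent-1-en-1-yl]methyl}zinc | Br[Zn]CC1=C[C@@H](C(I)=C)C[C@H]1O[Si](C)(C)C(C)(C)C
F4 | step 23 | 2-{[(3S,5R)-5-(TBSO)-3-(1-iodoethenyl)cyclopent-1-en-1-yl]methyl}-4,4,5,5-tetramethyl-1,3,2-dioxaborolane | CC1(C)OB(CC2=C[C@@H](C(I)=C)C[C@H]2O[Si](C)(C)C(C)(C)C)OC1(C)C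
F5 | step 27 | (5R)-epimer of 42 | C=C1[C@@H]2[C@@H](O[Si](C)(C)C(C)(C)C)[C@@H]([C@@H](C)[C@H](OC(C)=O)[C@H](C=C(C)C)OC(C)=O)C[C@@H](O)C(=C)[C@H]2C[C@H]1O[Si](C)(C)C(C)(C)C
F6 | step 27 | (2R,3S,4S)-2-[(2R,3aS,7R,8S,8aR)-2,8-bis(TBSO)-1,4-dimethylidene-5-oxodecahydroazulen-7-yl]-6-methylhept-5-ene-3,4-diyl diacetate | C=C1[C@@H]2[C@@H](O[Si](C)(C)C(C)(C)C)[C@@H]([C@@H](C)[C@H](OC(C)=O)[C@H](C=C(C)C)OC(C)=O)CC(=O)C(=C)[C@H]2C[C@H]1O[Si](C)(C)C(C)(C)C
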